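The constants used here stand for no real mixture, and the outcome is calculated.

Follow the reagent.

starting material 5.0 mM; reagent in the second phase 1.00 equiv; time 6.0 s; volume of the second phase over the first 2.0

- the target and product in the second phase together standing at 6.0 s, as a percentage of the starting material charged
- the change that raises the amount of target and product in the second phase together at 6.0 s, in percent of the starting material charged most ("none" if none brings more than 2 percentage points) (theta / zeta / eta / none)
- amount of target and product in the second phase together at 6.0 s, in percent of the starting material charged, after theta

- theta: doubling the transfer coefficient of step 3, all else as stated
- zeta: doubling the transfer coefficient of step 1, all else as stated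
- eta: doubling the amount of reagent in the second phase, all else as stated

- a species is counted by the starting material in it: one side product counts as two
- amounts and yields of target count product in the second phase too
- in the second phase: reagent in the second phase, product in the second phase; everything else is in the first
- charges count per volume of the first phase; a concentration in a rate is the amount of a species over the volume of its own phase; every rate counts per litre of the first phase
- run time (flask): 6.0 s

    reagent in the reaction phase ⇌ reagent in the second phase, rate k1*([reagent in the reaction phase] - [reagent in the second phase]/K1) per volume of the first phase (K1 = 2.5, k1 = 6.0 /s)
    starting material + reagent in the reaction phase → target (k2 = 43 /M/s)
    target ⇌ product in the second phase, rate k3*([target] - [product in the second phase]/K3) per volume of the first phase (K3 = 0.99, k3 = 0.091 /s)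
    target → decomposed product (k4 = 0.96 /s)
    reagent in the reaction phase → decomposed reagent (k5 = 0.0091 /s)
    starting material + target → side product (k6 = 11 /M/s)

1. The reagent starts in the second phase, but it reacts in the first. Its transfer relaxes with a half-life of 0.0963 s, far shorter than the 3.2 s half-life of reaction-phase reagent against starting material. So the partition keeps up. [reagent in the reaction phase] then stands near the free reagent level, the reagent charge divided by one plus partition ratio times volume ratio: 0.833 mM.

2. With starting material near its charge, the reaction is pseudo-first-order in that level, and target forms at 0.179 mM/s. Objection: both partners are consumed. Over 6.0 s this rate would use 21.5% of each equal charge, so the final rate is nearer 0.110 mM/s.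

3. Target should stay low, because its 0.72 s half-life by decomposition is short against 6.0 s. It should sit near a resting state, its level being making rate over loss constant. Objection: decomposition is not its sole loss. Adding transfer and side reaction gives 1.11 /s, and the first-phase level ends near 2.00%.

4. Objection: product in the second phase counts too. At a mean level of 2.62%, omitting the initial rise of 0.901 s and neglecting back-transfer, it collects 1.21%. This reckoning therefore gives 3.21%.

5. Under theta, the same sum gives 4.12%. Under zeta, the free reagent level stands as before: its formula holds no transfer coefficient. Under eta, the level and the starting making rate double, so this reckoning puts the gain near 3.21%, before the extra drain on starting material, against the 2 percentage points required. This reckoning chooses eta.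

The forecast, 3.4%, eta and 4.1%, is slightly higher on y and rests on this ground: “Reagent partitioning is fast”.

The flask gives 3.41%, and 4.06% after theta. The gains are 0.65 points for theta, 0.031 points for zeta and 2.6 points for eta, so the best change is eta.

The neighbour flask with 1.2 mM of starting material holds 78.8% of its reagent charge in the second phase at 6.00 s, so the free reagent level scales to 0.189 mM; it reads 0.188 mM and gives 1.05%. The main flask has not come to rest. At 60.0 s, 24.8% of the reagent charge remains in the second phase, so the level scales to 0.248 mM, and the reading is 0.245 mM. Ten times the time takes starting material from 82.4% to 32.1% and decomposed product from 12.8% to 61.7%, while target and product in the second phase together fall to 1.67%.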